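Retrosynthesis: the two O-acetyl spectator groups come off last. The C7–OH bond (water) and the C8–O4' ether bond are then cut together, which reduces the target to two copies of one phenol, sinapyl alcohol carried as its O9 acetate.
Enabling feature: ring B with its intact E-C7'=C8'–C9' propenol chain and ring A with C7–C8–C9 share one 4-oxy-3,5-dimethoxyphenyl-C3 skeleton. They differ only in the C8–O4' bond and the OH at C7, which is the pattern left by oxygen-to-C8 phenoxyl coupling and hydration of a ring A quinone methide.
Forward: the monomer C7=C8 bond is made from syringaldehyde, the ester is reduced and O9 is acetylated. Two monomers are then joined (C8–O4', then C7–O), the enantiomers are separated and the acetates removed. No ring is formed at any stage.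
Stereochemistry: C8 arises racemic in the coupling. C7 is set relative to C8 by the water addition, levelled by acid equilibration and sorted by chromatography, keeping threo. The absolute (7R,8R) configuration comes from resolution on a chiral phase.

Key step: step 4

Remark: lignan numbering is used (ring A–C7–C8–C9 for the glycerol unit, ring B–C7'=C8'–C9' for the propenol unit). The target SMILES reads as (7R,8R), the threo series. A racemate is written in the lists as both enantiomers joined by a dot.

Step 1
Reactants: 1 syringaldehyde; 2 monoethyl malonate (ethyl hydrogen malonate)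
Product: 3 ethyl (E)-sinapate
Conditions: pyridine, piperidine (cat.), 70 °C
Reagents that add atoms: none
Why: Knoevenagel–Doebner condensation with a malonic half ester, in which amine-catalysed condensation and decarboxylation give the thermodynamically preferred E-cinnamate directly at the ester level, and the ester cannot lose a second CO2 to a vinylphenol as the free acid can.

Step 2
Reactants: 3 ethyl (E)-sinapate
Product: 4 sinapyl alcohol [(E)-4-(3-hydroxyprop-1-enyl)-2,6-dimethoxyphenol]
Conditions: i-Bu2AlH (4 equiv), toluene, 0 °C; EtOH, then H2O
Reagents that add atoms: none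
Why: 1,2-reduction of an α,β-unsaturated ester with i-Bu2AlH, the standard preparation of monolignols, in which one equivalent is taken up by the phenol as its aluminium phenoxide and the rest reduces the ester to the allylic alcohol without touching the E double bond.

Step 3
Reactants: 4 sinapyl alcohol
Product: 5 sinapyl acetate [(E)-3-(4-hydroxy-3,5-dimethoxyphenyl)prop-2-enyl acetate]
Conditions: vinyl acetate (3 equiv), immobilised Candida antarctica lipase B, MTBE–THF, 30 °C
Reagents that add atoms: vinyl acetate, C=COC(C)=O
Why: lipase-catalysed irreversible transesterification, which acylates primary aliphatic alcohols but not a hindered phenol, is driven by tautomerisation of the released enol, and runs at neutral pH so that the labile p-hydroxycinnamyl ester survives.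

Step 4
Reactants: 5 sinapyl acetate (two molecules per molecule of product)
Product: 8 racemic threo 8-O-4' dimer 9,9'-diacetate, via phenoxyl radical 6 (not isolated), via quinone methide 7 (not isolated)
Conditions: Ag2O (0.55 equiv), 4 Å molecular sieves, CH2Cl2, rt, dark; filter through Celite; then 1,4-dioxane–H2O (1:1), HCl (0.05 M), rt; SiO2 chromatography
Reagents that add atoms: water, O
Why: Ag2O takes one electron and the proton from the phenol of 5 to give radical 6, whose spin is shared between O4 and C8; O4' of one radical bonds to C8 of a second (C8–O4' bond) to give quinone methide 7, and after the silver is filtered off acid-catalysed 1,6-addition of water to C7 (C7–O bond) restores ring A as a phenol. The closest known reaction type is the dehydrogenative dimerisation of monolignols, and Ag2O oxidation of O9-acylated sinapyl alcohol is a known entry to 8-O-4' structures; no ring is closed. The step needs 8-O-4' over the other coupling modes: the methoxy groups at C3 and C5 close off every ring carbon, and the O9 acetate denies the 8-8' bis(quinone methide) the double tetrahydrofuran closure that makes syringaresinol the main product from the free alcohol, besides removing the aliphatic OH groups that would add to C7 of 7. It also needs to stop at the dimer, which the dry first stage secures because 7 has no phenolic O–H and cannot be oxidised again. C8 is formed from a planar radical without chiral influence and is racemic; C7 is set relative to C8 by the face of 7 that water attacks, and with H8 held in the quinone methide plane by allylic strain the bulky 2,6-dimethoxyaryloxy group shields the face that leads to threo, so kinetic addition should lean to erythro. The free para phenol of ring A keeps the C7–O bond ionisable in the acidic medium, so holding the mixture there should level the two diastereomers, after which threo 8 is taken by chromatography and the erythro fraction is returned to the acid.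

Step 5
Reactants: 8 racemic threo 8-O-4' dimer 9,9'-diacetate
Product: 9 (7R,8R)-threo 8-O-4' dimer 9,9'-diacetate
Conditions: preparative HPLC, cellulose tris(3,5-dimethylphenylcarbamate) on silica, hexane–i-PrOH, rt
Reagents that add atoms: none
Why: direct chromatographic resolution on a polysaccharide carbamate phase, a method established for arylglycerol 8-O-4' ethers, in which the free C7 hydroxyl and the phenol supply the hydrogen-bond contacts, no bond at C7 or C8 is touched, and the (7R,8R) fraction is identified by MTPA ester analysis of the C7 carbinol on an aliquot.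

Step 6
Reactants: 9 (7R,8R)-threo 8-O-4' dimer 9,9'-diacetate
Product: 10 (7R,8R)-threo-syringylglycerol 8-O-4'-(sinapyl alcohol) ether (target)
Conditions: K2CO3 (cat.), MeOH, 0 °C, Ar; neutralise with acidic ion-exchange resin
Reagents that add atoms: none
Why: base-catalysed transesterification (Zemplén-type methanolysis) removes both primary acetates, while C7 and C8 carry no acidic hydrogen and the C7 hydroxyl does not leave from the phenolate at this temperature, so both centres are retained.

Compound list
1 | syringaldehyde (4-hydroxy-3,5-dimethoxybenzaldehyde) | COc1cc(C=O)cc(OC)c1O | starting material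
2 | monoethyl malonate (3-ethoxy-3-oxopropanoic acid) | CCOC(=O)CC(=O)O | starting material
3 | ethyl (E)-sinapate | CCOC(=O)/C=C/c1cc(OC)c(O)c(OC)c1 | intermediate
4 | sinapyl alcohol, (E)-4-(3-hydroxyprop-1-enyl)-2,6-dimethoxyphenol | COc1cc(/C=C/CO)cc(OC)c1O | intermediate
5 | sinapyl acetate, (E)-3-(4-hydroxy-3,5-dimethoxyphenyl)prop-2-enyl acetate | COc1cc(/C=C/COC(C)=O)cc(OC)c1O | intermediate
6 | 4-[(E)-3-acetoxyprop-1-enyl]-2,6-dimethoxyphenoxyl radical | COc1cc(/C=C/COC(C)=O)cc(OC)c1[O] | intermediate
7 | racemic 8-O-4' quinone methide, 4-{3-acetoxy-2-[4-((E)-3-acetoxyprop-1-enyl)-2,6-dimethoxyphenoxy]propylidene}-2,6-dimethoxycyclohexa-2,5-dien-1-one | COC1=CC(=C[C@@H](COC(C)=O)Oc2c(OC)cc(/C=C/COC(C)=O)cc2OC)C=C(OC)C1=O.COC1=CC(=C[C@H](COC(C)=O)Oc2c(OC)cc(/C=C/COC(C)=O)cc2OC)C=C(OC)C1=O | intermediate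
8 | racemic threo (7R,8R plus 7S,8S) 3-acetoxy-2-{4-[(E)-3-acetoxyprop-1-enyl]-2,6-dimethoxyphenoxy}-1-(4-hydroxy-3,5-dimethoxyphenyl)propan-1-ol | COc1cc([C@@H](O)[C@@H](COC(C)=O)Oc2c(OC)cc(/C=C/COC(C)=O)cc2OC)cc(OC)c1O.COc1cc([C@H](O)[C@H](COC(C)=O)Oc2c(OC)cc(/C=C/COC(C)=O)cc2OC)cc(OC)c1O | intermediate
9 | (7R,8R) enantiomer of 8 | COc1cc([C@@H](O)[C@@H](COC(C)=O)Oc2c(OC)cc(/C=C/COC(C)=O)cc2OC)cc(OC)c1O | intermediate
10 | (1R,2R)-1-(4-hydroxy-3,5-dimethoxyphenyl)-2-{4-[(E)-3-hydroxyprop-1-enyl]-2,6-dimethoxyphenoxy}propane-1,3-diol | COc1cc([C@@H](O)[C@@H](CO)Oc2c(OC)cc(/C=C/CO)cc2OC)cc(OC)c1O | target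

Total step count: 6. Longest linear sequence: 6 (from syringaldehyde 1 to 10).

Steps most likely to fail

Step 4. Several processes could erode the threo 8-O-4' dimer:
- residual 8-8' coupling;
- early hydration of the quinone methide by the water released in the oxidation, followed by renewed oxidation to oligomers;
- 1,6-loss of acetic acid from the phenol of 5 on the basic oxide surface;
- water addition mainly to the face opposite the aryloxy group, with acid levelling too slow to correct it.

The fallback builds the same skeleton ionically. It sets out from 3 and 1 and returns at 10, making steps 4 to 6 unnecessary.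
- Williamson alkylation of the phenol of 3 with (S)-4-benzyl-3-(bromoacetyl)oxazolidin-2-one (K2CO3, acetone) would give the aryloxyacetyl imide F1.
- Acetylation of 1 (Ac2O, pyridine) gives 4-O-acetylsyringaldehyde F2.
- The boron enolate of F1 (n-Bu2BOTf, Et3N, CH2Cl2, −78 to 0 °C) adds to F2 in an Evans syn aldol reaction to give the syn aldol imide F3. The auxiliary sets both centres through the chair transition state, and the syn relationship corresponds to threo. The (S)-auxiliary gives the arrangement that becomes (7R,8R).
- LiBH4 (THF–MeOH, 0 °C) reduces the imide to the C9 carbinol and strips the aryl acetate, giving the cinnamate ester triol F4.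
- i-Bu2AlH (CH2Cl2, −78 to 0 °C) reduces the cinnamate of F4 to the allylic alcohol of 10.

Step 5. Too small a separation factor, band overlap at preparative loading or poor solubility in the eluent could prevent clean separation of the enantiomers. The fallback replaces physical separation by enzymatic kinetic resolution. It sets out from 8 and returns at 10.
- Lipase-catalysed alcoholysis (Burkholderia cepacia lipase, n-BuOH, MTBE, 30 °C) should remove the remote O9' acetate from both enantiomers.
- The O9 acetate sits next to the C8 stereocentre and should be cleaved at different rates, as is known for primary 2-aryloxyalkyl esters.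
- For the case in which the (7S,8S) ester reacts faster, the mixture consists of the (7R,8R) 9-O-monoacetate F5 and the (7S,8S) tetraol F6, which are separable on silica.
- Methanolysis of F5 (K2CO3, MeOH, 0 °C) gives 10.
- If the enzyme shows the opposite preference, the tetraol fraction is 10 itself.

Step 3. Slow turnover because of limited substrate solubility, partial acylation of the phenol, or solvolytic loss of the allylic acetate during handling could spoil the monomer. The fallback protects everything and then frees one site. It sets out from 4 and returns at 5.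
- Peracetylation (Ac2O, pyridine, 0 °C) gives sinapyl alcohol 4,9-diacetate F7.
- Chemoselective cleavage of the more electrophilic aryl acetate with hydrazine acetate (DMF, rt) gives 5.

Further compounds
F1 | step 4 | (S)-4-benzyl-3-{[4-((E)-3-ethoxy-3-oxoprop-1-enyl)-2,6-dimethoxyphenoxy]acetyl}oxazolidin-2-one | O=C(COc1c(OC)cc(/C=C/C(=O)OCC)cc1OC)N3[C@@H](Cc2ccccc2)COC3=O
F2 | step 4 | 4-O-acetylsyringaldehyde (4-acetoxy-3,5-dimethoxybenzaldehyde) | CC(=O)Oc1c(OC)cc(C=O)cc1OC
F3 | step 4 | (S)-4-benzyl-3-[(2S,3R)-3-(4-acetoxy-3,5-dimethoxyphenyl)-2-{4-[(E)-3-ethoxy-3-oxoprop-1-enyl]-2,6-dimethoxyphenoxy}-3-hydroxypropanoyl]oxazolidin-2-one | COc1cc([C@@H](O)[C@@H](C(=O)N2[C@@H](Cc3ccccc3)COC2=O)Oc4c(OC)cc(/C=C/C(=O)OCC)cc4OC)cc(OC)c1OC(C)=O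
F4 | step 4 | ethyl (E)-3-{4-[(1R,2R)-1,3-dihydroxy-1-(4-hydroxy-3,5-dimethoxyphenyl)propan-2-yloxy]-3,5-dimethoxyphenyl}acrylate | COc1cc([C@@H](O)[C@@H](CO)Oc2c(OC)cc(/C=C/C(=O)OCC)cc2OC)cc(OC)c1O
F5 | step 5 | (7R,8R)-threo 8-O-4' dimer 9-O-monoacetate (O9' free) | COc1cc([C@@H](O)[C@@H](COC(C)=O)Oc2c(OC)cc(/C=C/CO)cc2OC)cc(OC)c1O
F6 | step 5 | (7S,8S)-threo-syringylglycerol 8-O-4'-(sinapyl alcohol) ether | COc1cc([C@H](O)[C@H](CO)Oc2c(OC)cc(/C=C/CO)cc2OC)cc(OC)c1O
F7 | step 3 | sinapyl alcohol 4,9-diacetate, (E)-3-(4-acetoxy-3,5-dimethoxyphenyl)prop-2-enyl acetate | COc1cc(/C=C/COC(C)=O)cc(OC)c1OC(C)=O
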